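# Proposed synthesis of CNP0210944.0: ring A grown on the ether oxygen by a tetraketide aldol fold

## The problem

Target 16 is a diaryl ether of two hexasubstituted benzene rings. Ring A carries C1 CO2Me, C2 CH3, C3 O-aryl, C4 OH, C5 CH3 and C6 OH; ring B carries C1' ether O, C2' CHO, C3' OH, C4' Cl, C5' CH3 and C6' CO2H. The ether oxygen is flanked by four ortho substituents (C2 CH3, C4 OH, C2' CHO, C6' CO2H), so aryl–oxygen coupling or SNAr between two finished rings would meet severe crowding and an electron-rich partner on each side. There are no stereocentres; the task is regiochemical (twelve different ring positions) and chemoselective. Two carboxyl groups must end differently (methyl ester on ring A, free acid on ring B) and three phenols must end free. The salicylaldehyde unit of ring B will not survive carbanions, so the formyl group has to come late. The aryl chloride limits reductive deprotection, and the ring B carboxyl must never be activated next to the C4 hydroxyl, which could close a seven-membered lactone. The enabling feature is that ring A is a 3-methylorsellinate, the aromatised form of a C-methylated tetraketide: the C1–C2 bond is an aldol bond between a β-keto ester methylene and a methyl ketone, C4 and C6 are former ketones, and C3 is an sp3 carbon between two carbonyls in the open chain. That carbon can receive the ring B phenol by SN2 before ring A exists. Ring B has the 5-chlorohaematommic acid pattern, which can be built on orsellinic acid 1.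

## Retrosynthesis

**Ring B acid (16 ⇒ 15).** The O–CH2Ph bond of a benzyl ester is cut last. A benzyl ester tells the ring B carboxyl apart from the ring A methyl ester and falls under neutral hydrogenolysis. A tert-butyl ester was rejected because it would not survive the acidic ketal chemistry earlier in the route. The forward step must spare the aryl chloride and the chelated aldehyde.

**Formyl group (15 ⇒ 13 ⇒ 12).** The C2'–CHO bond is cut next. C2' is the only unsubstituted aromatic carbon in 13 and lies ortho to the free C3' hydroxyl, the situation in which orsellinates are formylated to haematommates. The phenol must therefore be free while the benzyl ester stays, so the C3' oxygen is carried as an allyl ether (12), removable with zerovalent palladium. Formylating earlier would expose an aldehyde to the dianion chemistry.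

**Ring A (12 ⇒ 11 ⇒ 10), the key cut.** Bond C1–C2 is cut and the arene is unfolded to the 3,5,7-triketo ester 11, masked at the future C2 carbonyl as dioxolane 10. Cutting the aryl–oxygen bond instead would demand a tetra-ortho-substituted coupling. Cutting C4–C5 or C5–C6 would need an acylphloroglucinol-type fold that the C3 substituent forbids. The precursor is an open chain with no aromatic ring A; its two stereocentres are irrelevant. The forward reaction must unmask one ketone and steer the chain into the C1-to-C2 aldol and no other fold.

**Chain (10 ⇒ 7 + 9, from 8).** The bond between the future C4 carbonyl and the methyl-bearing future C5 is cut, giving α-aryloxy ester 7 and the dianion 9 of methyl 3-oxopentanoate 8. This is the classical γ-acylation of a β-keto ester dianion, and 8 supplies C1, C6, C5 with its methyl, and the ester in one commercial piece. The masked ketone in 7 is essential, since a free β-keto ester would simply be deprotonated. The forward step needs addition to a hindered ester to beat proton transfer.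

**Ether oxygen (7 ⇒ 6 ⇒ 4 + 5).** The ketal is removed and the O–C(sp3) bond is cut, giving phenol 4 and ethyl 2-chloroacetoacetate 5. Here the crowded diaryl ether is reduced to a Williamson alkylation of a phenol by a doubly activated chloride. The only demand is that the chelated phenol of 4 be nucleophilic enough.

**Ring B phenol (4 ⇒ 3 ⇒ 2 ⇒ 1).** Allyl ether, chlorine and benzyl ester are removed in turn, back to orsellinic acid 1. Chlorination is placed before allylation, while both hydroxyls are free, because the site preference (para to the chelated hydroxyl) is established for that substitution pattern. The non-chelated hydroxyl is then the only one that alkylates readily.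

## Roads not taken

**Alternative 1:** Ring B is cut at C4'–C5' and C6'–C1'. The 6-aryloxy-4-benzyloxy-3-chloro-2-pyranone A2, carrying ring A on its C6 oxygen, would add benzyl but-2-ynoate A3 in a thermal [4+2] cycloaddition, and the bridged lactone would lose CO2 to give the fully benzylated diaryl ether A1.
- Merits: the polarity is matched, since the donor-activated, chlorine-bearing pyranone terminus should bond to the methyl-bearing alkyne carbon. Four ring B substituents arrive in one step. The ether oxygen is attached by addition–elimination on a pyranone, not on a crowded arene.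
- Weak points: A2 requires the ring A phenol A4, a pentasubstituted arene with three differentiated oxygens that is as hard to make as ring A itself. That phenol is flanked by methyl and benzyloxy groups when it must attack a 6-halopyranone. But-2-ynoates are sluggish dienophiles and would need prolonged heating well above 100 °C. A1 must still be formylated between two ether oxygens with no free phenol to direct the reagent, and then lose four benzyl groups beside Cl and CHO.
- Comparison: this road is more convergent than the chosen one and handles no enolisable polycarbonyl chain. The chosen plan sets against it that ring A comes from two bulk β-keto esters, ring B comes nearly complete from orsellinic acid, and no hexasubstituted phenol has to be prepared separately.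

**Alternative 2:** Ring B is cut at C1'–C2' and C5'–C6'. (E)-4-Methoxy-2-(trimethylsilyloxy)penta-1,3-diene A6 would add to the tert-butyl 3-aryloxypropiolate A7 derived from phenol A4, and 1,4-loss of methanol would aromatise the adduct to A5.
- Merits: two C–C bonds form under mild conditions, the diene fixes the hydroxyl/methyl/ester pattern, and aryl–oxygen coupling is again avoided.
- Weak points: the aryloxy group makes A7 an ynol ether, electron-rich at the carbon that must accept the nucleophilic diene terminus, hard to prepare from a hindered phenol and easily hydrolysed. A5 lacks both chlorine and formyl, so two electrophilic substitutions at C2' and C4', both ortho to the same hydroxyl, must be told apart. Phenol A4 is needed as in alternative 1. Two kinds of protecting group remain on three sites.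
- Comparison: the key step is milder than a triketo ester fold. The chosen plan places chlorine on an orsellinate, where the site preference is known, leaves a single open position for formylation, and needs three steps after its key step, not four or more.

**Alternative 3:** Ring A is taken apart at C1–C2, C4–C5, C1–C6 and C3–C4. Irradiation of diazo keto ester A9, with ring B already attached as an enol ether, would trigger Wolff migration to a vinylketene. This would add to 1-(triisopropylsilyloxy)propyne A10; ring opening of the cyclobutenone and six-electron electrocyclisation would give A8.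
- Merits: every substituent position is fixed by mechanism, the route is convergent, and the C4 and C6 oxygens emerge differentiated.
- Weak points: the ketene carries an ester and is therefore a 2-oxoketene, for which hetero-[4+2] addition to the electron-rich alkyne competes with the [2+2] step. Wolff rearrangement of 2-diazo-1,3-dicarbonyl compounds is less clean than that of simple diazo ketones. The ring closure must create a hexasubstituted arene. A9 and A10 each need several steps, A10 is moisture-sensitive, and a desilylation is added after the key step.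
- Comparison: in regiochemical certainty this road is better than a biomimetic fold, which has to be steered among several cyclisation modes. The chosen plan sets against it direct precedent for the aldol fold in orsellinate synthesis, purely thermal operations, two commodity building blocks, and a C3 oxygen substituent that itself blocks the main competing (Claisen) fold.

Key step: step 7

Remark on the chemistry: the first chlorine is assumed to enter benzyl orsellinate at C5 (para to the chelated hydroxyl), as in other orsellinate esters and orcylaldehyde. β-Dicarbonyl compounds are drawn as keto forms, and chain stereocentres are left unassigned because aromatisation erases them.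

## Route

Step 1
Reactants: 1 orsellinic acid (2,4-dihydroxy-6-methylbenzoic acid)
Product: 2 benzyl 2,4-dihydroxy-6-methylbenzoate
Conditions: BnBr (1.05 equiv), KHCO3 (1.2 equiv), DMF, rt
Reagents that add atoms: benzyl bromide, BrCc1ccccc1
Why: Carboxylate O-alkylation (SN2); hydrogen carbonate ionises only the carboxylic acid, so both phenols stay free, and room temperature avoids decarboxylation of the β-resorcylic acid.

Step 2
Reactants: 2 benzyl 2,4-dihydroxy-6-methylbenzoate
Product: 3 benzyl 3-chloro-4,6-dihydroxy-2-methylbenzoate
Conditions: SO2Cl2 (1.05 equiv), Et2O, 0 °C to rt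
Reagents that add atoms: sulfuryl chloride, O=S(=O)(Cl)Cl
Why: Electrophilic aromatic chlorination; in orsellinate esters the first chlorine is expected para to the chelated hydroxyl and ortho to the free one (orsellinate C5), and one equivalent at low temperature limits dichlorination, any C3 isomer being separable.

Step 3
Reactants: 3 benzyl 3-chloro-4,6-dihydroxy-2-methylbenzoate
Product: 4 benzyl 4-(allyloxy)-3-chloro-6-hydroxy-2-methylbenzoate
Conditions: allyl bromide (1.1 equiv), K2CO3 (1.1 equiv), acetone, reflux
Reagents that add atoms: allyl bromide, C=CCBr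
Why: Williamson ether synthesis; the hydroxyl para to the ester and ortho to chlorine is the more acidic and is not hydrogen-bonded, whereas the other is chelated to the ester carbonyl and stays free.

Step 4
Reactants: 4 benzyl 4-(allyloxy)-3-chloro-6-hydroxy-2-methylbenzoate; 5 ethyl 2-chloro-3-oxobutanoate (ethyl 2-chloroacetoacetate, racemic)
Product: 6 ethyl 2-[5-(allyloxy)-2-(benzyloxycarbonyl)-4-chloro-3-methylphenoxy]-3-oxobutanoate (racemic)
Conditions: 5 (1.5 equiv), K2CO3 (2 equiv), DMF, 45 °C
Reagents that add atoms: none
Why: SN2 O-alkylation of the phenoxide by a chloride activated by two carbonyl groups, the known first step of the aryloxy ketone route to benzofurans; the acidic product rests as its enolate and does not react further.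

Step 5
Reactants: 6 ethyl 2-[5-(allyloxy)-2-(benzyloxycarbonyl)-4-chloro-3-methylphenoxy]-3-oxobutanoate
Product: 7 ethyl 2-[5-(allyloxy)-2-(benzyloxycarbonyl)-4-chloro-3-methylphenoxy]-2-(2-methyl-1,3-dioxolan-2-yl)acetate (racemic)
Conditions: TMSOCH2CH2OTMS (2 equiv), TMSOTf (5 mol %), CH2Cl2, −78 to −20 °C; pyridine quench
Reagents that add atoms: 1,2-bis(trimethylsilyloxy)ethane, C[Si](C)(C)OCCO[Si](C)(C)C
Why: Noyori ketalisation; the aprotic low-temperature conditions mask the ketone without the hot Brønsted acid that would invite cyclodehydration of the aryloxy ketone onto C2' of ring B, and the benzyl ester and allyl ether are inert.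

Step 6
Reactants: 7 ethyl 2-[5-(allyloxy)-2-(benzyloxycarbonyl)-4-chloro-3-methylphenoxy]-2-(2-methyl-1,3-dioxolan-2-yl)acetate; 8 methyl 3-oxopentanoate
Product: 10 methyl 6-[5-(allyloxy)-2-(benzyloxycarbonyl)-4-chloro-3-methylphenoxy]-4-methyl-6-(2-methyl-1,3-dioxolan-2-yl)-3,5-dioxohexanoate, via dilithium dianion of methyl 3-oxopentanoate 9 (not isolated)
Conditions: 8 (3 equiv), LiN(iPr)2 (6.0 equiv), THF, 0 °C; then 7, −78 to −20 °C; cold 1 M HCl
Reagents that add atoms: none
Why: Huckin–Weiler γ-acylation of a β-keto ester dianion (Claisen condensation) by an ester, as in the acylation of acetoacetate dianion with ketal-protected acetoacetate; excess dianion absorbs the acidic product, and the ring B benzyl ester is shielded by its two ortho substituents.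

Step 7
Reactants: 10 methyl 6-[5-(allyloxy)-2-(benzyloxycarbonyl)-4-chloro-3-methylphenoxy]-4-methyl-6-(2-methyl-1,3-dioxolan-2-yl)-3,5-dioxohexanoate
Product: 12 methyl 3-[5-(allyloxy)-2-(benzyloxycarbonyl)-4-chloro-3-methylphenoxy]-4,6-dihydroxy-2,5-dimethylbenzoate, via free triketo ester 11 (not isolated)
Conditions: 1 M aq. HCl, THF, 40 °C; then aq. K2CO3 to pH 9–10, rt; 1 M HCl work-up
Reagents that add atoms: none
Why: Aqueous acid hydrolyses the dioxolane to the methyl ketone of triketo ester 11; on basification the methylene between the ester and the future C6 ketone is enolised and adds to that ketone, forming bond C1–C2. Ring A closes in a 6-(enolexo)-exo-trig aldol, and loss of water with enolisation of the C4 and C6 carbonyls gives the resorcinol irreversibly. The closest known reaction type is the aldol aromatisation of 3,5,7-triketo esters to orsellinates, the laboratory copy of the polyketide fold. No stereocentre is created, and the two chain stereocentres (future C3 and C5) are erased. The selectivity needed is carbon–carbon closure at C1–C2 over lactonisation to a 4-hydroxy-2-pyranone, cyclodehydration through oxygen in the acid stage, and aldol of the terminal methyl onto the future C6 carbonyl. The substrate secures it: the ester-flanked methylene is the most acidic unsubstituted carbon, lactonisation needs heat and an amidine base whereas the aldol runs at room temperature in weak aqueous base, and the Claisen fold is blocked because its nucleophilic carbon is the aryloxy-bearing C3, which would become quaternary and could not aromatise. The benzyl ester, allyl ether and methyl ester tolerate dilute acid and carbonate at these temperatures.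

Step 8
Reactants: 12 methyl 3-[5-(allyloxy)-2-(benzyloxycarbonyl)-4-chloro-3-methylphenoxy]-4,6-dihydroxy-2,5-dimethylbenzoate
Product: 13 methyl 3-[2-(benzyloxycarbonyl)-4-chloro-5-hydroxy-3-methylphenoxy]-4,6-dihydroxy-2,5-dimethylbenzoate
Conditions: Pd(PPh3)4 (5 mol %), morpholine (10 equiv), THF, rt
Reagents that add atoms: none
Why: Tsuji–Trost deallylation; zerovalent palladium ionises the aryl allyl ether and morpholine traps the π-allyl complex, while the benzyl ester, methyl ester and hindered aryl chloride do not react at room temperature.

Step 9
Reactants: 13 methyl 3-[2-(benzyloxycarbonyl)-4-chloro-5-hydroxy-3-methylphenoxy]-4,6-dihydroxy-2,5-dimethylbenzoate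
Product: 15 methyl 3-[2-(benzyloxycarbonyl)-4-chloro-6-formyl-5-hydroxy-3-methylphenoxy]-4,6-dihydroxy-2,5-dimethylbenzoate, via chloro(methoxy)methyl arene 14 (not isolated)
Conditions: Cl2CHOMe (2 equiv), TiCl4 (5 equiv), CH2Cl2, −20 to 0 °C; then 1 M aq. HCl
Reagents that add atoms: dichloromethyl methyl ether, COC(Cl)Cl; water, O
Why: Rieche formylation; the titanium phenoxide of the C3' hydroxyl delivers the electrophile to C2', the only unsubstituted aromatic carbon in the molecule and ortho to two oxygens, as in the formylation of orsellinates to haematommates, and the α-chloro ether 14 is hydrolysed on work-up.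

Step 10
Reactants: 15 methyl 3-[2-(benzyloxycarbonyl)-4-chloro-6-formyl-5-hydroxy-3-methylphenoxy]-4,6-dihydroxy-2,5-dimethylbenzoate
Product: 16 3-chloro-6-[2,4-dihydroxy-5-(methoxycarbonyl)-3,6-dimethylphenoxy]-5-formyl-4-hydroxy-2-methylbenzoic acid (target)
Conditions: H2 (1 atm), 10% Pd/C, EtOAc, rt, stopped after one equivalent of H2
Reagents that add atoms: none
Why: Catalytic hydrogenolysis of the benzyl ester under neutral conditions; benzylic C–O cleavage should be faster than reduction of the chelated aldehyde or of the flanked aryl chloride, and the methyl ester is untouched.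

## Compound list

1 | orsellinic acid (2,4-dihydroxy-6-methylbenzoic acid) | Cc1cc(O)cc(O)c1C(=O)O | starting material
2 | benzyl 2,4-dihydroxy-6-methylbenzoate | Cc1cc(O)cc(O)c1C(=O)OCc1ccccc1 | intermediate
3 | benzyl 3-chloro-4,6-dihydroxy-2-methylbenzoate | Cc1c(Cl)c(O)cc(O)c1C(=O)OCc1ccccc1 | intermediate
4 | benzyl 4-(allyloxy)-3-chloro-6-hydroxy-2-methylbenzoate | Cc1c(Cl)c(OCC=C)cc(O)c1C(=O)OCc1ccccc1 | intermediate
5 | ethyl 2-chloro-3-oxobutanoate (racemic) | CCOC(=O)C(Cl)C(C)=O | starting material
6 | ethyl 2-[5-(allyloxy)-2-(benzyloxycarbonyl)-4-chloro-3-methylphenoxy]-3-oxobutanoate (racemic) | CCOC(=O)C(Oc1cc(OCC=C)c(Cl)c(C)c1C(=O)OCc1ccccc1)C(C)=O | intermediate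
7 | ethyl 2-[5-(allyloxy)-2-(benzyloxycarbonyl)-4-chloro-3-methylphenoxy]-2-(2-methyl-1,3-dioxolan-2-yl)acetate (racemic) | CCOC(=O)C(Oc1cc(OCC=C)c(Cl)c(C)c1C(=O)OCc1ccccc1)C1(C)OCCO1 | intermediate
8 | methyl 3-oxopentanoate | CCC(=O)CC(=O)OC | starting material
9 | dilithium dianion of methyl 3-oxopentanoate (not isolated) | [Li+].[Li+].C[CH-]C(=O)[CH-]C(=O)OC | intermediate
10 | methyl 6-[5-(allyloxy)-2-(benzyloxycarbonyl)-4-chloro-3-methylphenoxy]-4-methyl-6-(2-methyl-1,3-dioxolan-2-yl)-3,5-dioxohexanoate (mixture of epimers) | COC(=O)CC(=O)C(C)C(=O)C(Oc1cc(OCC=C)c(Cl)c(C)c1C(=O)OCc1ccccc1)C1(C)OCCO1 | intermediate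
11 | methyl 6-[5-(allyloxy)-2-(benzyloxycarbonyl)-4-chloro-3-methylphenoxy]-4-methyl-3,5,7-trioxooctanoate (not isolated) | COC(=O)CC(=O)C(C)C(=O)C(Oc1cc(OCC=C)c(Cl)c(C)c1C(=O)OCc1ccccc1)C(C)=O | intermediate
12 | methyl 3-[5-(allyloxy)-2-(benzyloxycarbonyl)-4-chloro-3-methylphenoxy]-4,6-dihydroxy-2,5-dimethylbenzoate | COC(=O)c1c(C)c(Oc2cc(OCC=C)c(Cl)c(C)c2C(=O)OCc2ccccc2)c(O)c(C)c1O | intermediate
13 | methyl 3-[2-(benzyloxycarbonyl)-4-chloro-5-hydroxy-3-methylphenoxy]-4,6-dihydroxy-2,5-dimethylbenzoate | COC(=O)c1c(C)c(Oc2cc(O)c(Cl)c(C)c2C(=O)OCc2ccccc2)c(O)c(C)c1O | intermediate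
14 | methyl 3-{2-(benzyloxycarbonyl)-4-chloro-6-[chloro(methoxy)methyl]-5-hydroxy-3-methylphenoxy}-4,6-dihydroxy-2,5-dimethylbenzoate (not isolated) | COC(=O)c1c(C)c(Oc2c(C(Cl)OC)c(O)c(Cl)c(C)c2C(=O)OCc2ccccc2)c(O)c(C)c1O | intermediate
15 | methyl 3-[2-(benzyloxycarbonyl)-4-chloro-6-formyl-5-hydroxy-3-methylphenoxy]-4,6-dihydroxy-2,5-dimethylbenzoate | COC(=O)c1c(C)c(Oc2c(C=O)c(O)c(Cl)c(C)c2C(=O)OCc2ccccc2)c(O)c(C)c1O | intermediate
16 | 3-chloro-6-[2,4-dihydroxy-5-(methoxycarbonyl)-3,6-dimethylphenoxy]-5-formyl-4-hydroxy-2-methylbenzoic acid | COC(=O)c1c(C)c(Oc2c(C=O)c(O)c(Cl)c(C)c2C(=O)O)c(O)c(C)c1O | target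

## Step count and least certain steps

Total: 10 steps. Longest linear sequence: 10 steps, from orsellinic acid 1; compounds 5 and 8 are commercial and enter directly.

**Step 7 (key step).** The dioxolane carbon sits next to the aryloxy-bearing carbon and a β-carbonyl, so its ionisation is slow. Prolonged acid exposure could let the freed triketone cyclodehydrate through oxygen, or let the β-keto ester hydrolyse and decarboxylate. In the base stage, lactonisation of the diketo ester onto its own ester can compete with the aldol. The fallback turns that lactonisation into a protecting step and sets out from 10. DBU in toluene at 80 °C should close the diketo ester to 6-{[5-(allyloxy)-2-(benzyloxycarbonyl)-4-chloro-3-methylphenoxy](2-methyl-1,3-dioxolan-2-yl)methyl}-4-hydroxy-5-methyl-2H-pyran-2-one F1. The pyranone tolerates strong aqueous acid, so TFA–water at rt can then remove the ketal to give 6-{1-[5-(allyloxy)-2-(benzyloxycarbonyl)-4-chloro-3-methylphenoxy]-2-oxopropyl}-4-hydroxy-5-methyl-2H-pyran-2-one F2. NaOMe in MeOH should open the lactone to the enolate of the methyl triketo ester, which folds by the same C1–C2 aldol; this is the known base conversion of 6-(2-oxoalkyl)-4-hydroxy-2-pyranones into resorcylates. The route is rejoined at 12.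

**Step 6.** Proton transfer from the α-aryloxy ester to the dianion may outrun addition, because the carbonyl is shielded by the quaternary ketal carbon and the ortho-substituted aryloxy group. The resulting ester enolate could then eliminate the ketal oxygen or attack the ring B ester. The fallback lowers the oxidation level of the electrophile and sets out from 7. iBu2AlH (1.1 equiv, toluene, −78 °C) should reduce the aliphatic ester, which is far less hindered than the ring B ester, to benzyl 4-(allyloxy)-3-chloro-2-methyl-6-[1-(2-methyl-1,3-dioxolan-2-yl)-2-oxoethoxy]benzoate F3. Dianion 9 adds to aldehydes at −78 °C faster than it deprotonates them and should give methyl 6-[5-(allyloxy)-2-(benzyloxycarbonyl)-4-chloro-3-methylphenoxy]-5-hydroxy-4-methyl-6-(2-methyl-1,3-dioxolan-2-yl)-3-oxohexanoate F4. Dess–Martin periodinane in CH2Cl2 then oxidises the 5-hydroxy-3-keto ester to the diketo ester, rejoining the route at 10.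

**Step 4.** The chelated, ortho-substituted phenoxide is a weak nucleophile, while the chloro keto ester is consumed by base through enolisation, self-condensation and deacetylation, so substitution may stall. The fallback replaces SN2 by carbene O–H insertion and sets out from 4. Ethyl 2-diazo-3-oxobutanoate F5, made from ethyl acetoacetate by diazo transfer with 4-acetamidobenzenesulfonyl azide and Et3N, with Rh2(OAc)4 (1 mol %) in CH2Cl2 at reflux should insert into the phenolic O–H without any base. The route is rejoined at 6.

**Step 9.** Substitution at C2' may be slow because that carbon lies between the hydroxyl and the tetra-ortho-substituted ether. Long contact with TiCl4 can cleave the benzyl ester, after which the free acid would consume the formylating agent. The fallback delivers the carbon intramolecularly from the allyl ether and sets out from 12, skipping step 8. Heating in N,N-diethylaniline at about 190 °C should effect aromatic Claisen rearrangement to C2' (C4' is blocked by chlorine), giving methyl 3-[6-allyl-2-(benzyloxycarbonyl)-4-chloro-5-hydroxy-3-methylphenoxy]-4,6-dihydroxy-2,5-dimethylbenzoate F6. RuHCl(CO)(PPh3)3 in toluene at 80 °C should move the double bond into conjugation to give methyl 3-{2-(benzyloxycarbonyl)-4-chloro-5-hydroxy-3-methyl-6-[(E)-prop-1-enyl]phenoxy}-4,6-dihydroxy-2,5-dimethylbenzoate F7. OsO4 (cat.) and NaIO4 with 2,6-lutidine in dioxane–water should cleave the alkene to the aldehyde, rejoining the route at 15.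

## Further compounds

F1 | step 7 | 6-{[5-(allyloxy)-2-(benzyloxycarbonyl)-4-chloro-3-methylphenoxy](2-methyl-1,3-dioxolan-2-yl)methyl}-4-hydroxy-5-methyl-2H-pyran-2-one | Cc1c(O)cc(=O)oc1C(Oc1cc(OCC=C)c(Cl)c(C)c1C(=O)OCc1ccccc1)C1(C)OCCO1
F2 | step 7 | 6-{1-[5-(allyloxy)-2-(benzyloxycarbonyl)-4-chloro-3-methylphenoxy]-2-oxopropyl}-4-hydroxy-5-methyl-2H-pyran-2-one | Cc1c(O)cc(=O)oc1C(Oc1cc(OCC=C)c(Cl)c(C)c1C(=O)OCc1ccccc1)C(C)=O
F3 | step 6 | benzyl 4-(allyloxy)-3-chloro-2-methyl-6-[1-(2-methyl-1,3-dioxolan-2-yl)-2-oxoethoxy]benzoate | O=CC(Oc1cc(OCC=C)c(Cl)c(C)c1C(=O)OCc1ccccc1)C1(C)OCCO1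
F4 | step 6 | methyl 6-[5-(allyloxy)-2-(benzyloxycarbonyl)-4-chloro-3-methylphenoxy]-5-hydroxy-4-methyl-6-(2-methyl-1,3-dioxolan-2-yl)-3-oxohexanoate | COC(=O)CC(=O)C(C)C(O)C(Oc1cc(OCC=C)c(Cl)c(C)c1C(=O)OCc1ccccc1)C1(C)OCCO1
F5 | step 4 | ethyl 2-diazo-3-oxobutanoate | CCOC(=O)C(=[N+]=[N-])C(C)=O
F6 | step 9 | methyl 3-[6-allyl-2-(benzyloxycarbonyl)-4-chloro-5-hydroxy-3-methylphenoxy]-4,6-dihydroxy-2,5-dimethylbenzoate | COC(=O)c1c(C)c(Oc2c(CC=C)c(O)c(Cl)c(C)c2C(=O)OCc2ccccc2)c(O)c(C)c1O
F7 | step 9 | methyl 3-{2-(benzyloxycarbonyl)-4-chloro-5-hydroxy-3-methyl-6-[(E)-prop-1-enyl]phenoxy}-4,6-dihydroxy-2,5-dimethylbenzoate | COC(=O)c1c(C)c(Oc2c(/C=C/C)c(O)c(Cl)c(C)c2C(=O)OCc2ccccc2)c(O)c(C)c1O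
A1 | alternative 1 | benzyl 6-[2,4-bis(benzyloxy)-5-(methoxycarbonyl)-3,6-dimethylphenoxy]-4-(benzyloxy)-3-chloro-2-methylbenzoate | COC(=O)c1c(C)c(Oc2cc(OCc3ccccc3)c(Cl)c(C)c2C(=O)OCc2ccccc2)c(OCc2ccccc2)c(C)c1OCc1ccccc1
A2 | alternative 1 | methyl 2,4-bis(benzyloxy)-5-{[4-(benzyloxy)-5-chloro-6-oxo-6H-pyran-2-yl]oxy}-3,6-dimethylbenzoate | COC(=O)c1c(C)c(OC2=CC(OCc3ccccc3)=C(Cl)C(=O)O2)c(OCc2ccccc2)c(C)c1OCc1ccccc1
A3 | alternative 1 | benzyl but-2-ynoate | CC#CC(=O)OCc1ccccc1
A4 | alternative 1 | methyl 2,4-bis(benzyloxy)-5-hydroxy-3,6-dimethylbenzoate | COC(=O)c1c(C)c(O)c(OCc2ccccc2)c(C)c1OCc1ccccc1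
A5 | alternative 2 | tert-butyl 2-[2,4-bis(benzyloxy)-5-(methoxycarbonyl)-3,6-dimethylphenoxy]-4-hydroxy-6-methylbenzoate | COC(=O)c1c(C)c(Oc2cc(O)cc(C)c2C(=O)OC(C)(C)C)c(OCc2ccccc2)c(C)c1OCc1ccccc1
A6 | alternative 2 | (E)-4-methoxy-2-(trimethylsilyloxy)penta-1,3-diene | C=C(O[Si](C)(C)C)/C=C(\C)OC
A7 | alternative 2 | methyl 2,4-bis(benzyloxy)-5-[(3-tert-butoxy-3-oxoprop-1-yn-1-yl)oxy]-3,6-dimethylbenzoate | COC(=O)c1c(C)c(OC#CC(=O)OC(C)(C)C)c(OCc2ccccc2)c(C)c1OCc1ccccc1
A8 | alternative 3 | tert-butyl 4-(benzyloxy)-3-chloro-6-[2-hydroxy-5-(methoxycarbonyl)-3,6-dimethyl-4-(triisopropylsilyloxy)phenoxy]-2-methylbenzoate | COC(=O)c1c(C)c(Oc2cc(OCc3ccccc3)c(Cl)c(C)c2C(=O)OC(C)(C)C)c(O)c(C)c1O[Si](C(C)C)(C(C)C)C(C)C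
A9 | alternative 3 | methyl (E)-5-[5-(benzyloxy)-2-(tert-butoxycarbonyl)-4-chloro-3-methylphenoxy]-2-diazo-4-methyl-3-oxopent-4-enoate | COC(=O)C(=[N+]=[N-])C(=O)/C(C)=C/Oc1cc(OCc2ccccc2)c(Cl)c(C)c1C(=O)OC(C)(C)C
A10 | alternative 3 | 1-(triisopropylsilyloxy)propyne | CC#CO[Si](C(C)C)(C(C)C)C(C)C
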